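## Retrosynthetic overview

1. The C9–Br bond is made last by Appel inversion of a (9S)-carbinol; the (E)-C3=C15HBr unit comes from Wittig bromomethylenation of a ring B enone (C3=O).
2. The ring B enone and the cis-7,9-diol arise together from a spiro vinylogous-ester epoxy alcohol (hydride opening plus Stork–Danheiser transposition); C9 is set by CBS reduction and C7 by hydroxyl-directed epoxidation.
3. Key disconnection C6–C11: ring A is closed onto the intact ring B by attack of nucleophilic C6 on the gem-dimethyl carbon C11 of a 9-oxobisabolane-type dienone. This is the bond and polarity of the γ-bisabolene → chamigrene spirocyclisation, run enantioselectively so that it sets the spiro centre.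
4. That precursor is assembled by Michael union (C6–C7) of 3-ethoxycyclohex-2-en-1-one with 2-methylhept-2-en-5-yn-4-one, itself made from 3-methylbut-2-enoyl chloride and silylpropyne.
5. Ring order: ring B is bought as the cyclohexenone; ring A is the only ring formed (step 3).

Assumption/numbering: chamigrane locants are used throughout (ring B = C1–C5, spiro atom C6, ring A = C7–C11, C12/C13 = methyls on C11, C14 = methyl on C7, C15 = exocyclic carbon on C3); in these locants the target is (3E,6S,7S,9R).

## Route

Step 1
Reactants: 1 3-methylbut-2-enoyl chloride; 2 trimethyl(prop-1-yn-1-yl)silane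
Product: 3 2-methylhept-2-en-5-yn-4-one
Conditions: AlCl3 (1.1 equiv), CH2Cl2, 0 °C, 1 h; ice/water quench
Reagents that add atoms: none
Why: Friedel–Crafts-type ipso-acylation of an alkynylsilane, in which the acylium ion from 1 attacks the silicon-bearing alkyne carbon (β-silyl cation control) and loss of the silyl group gives the ynone regiospecifically, with no stereocentre formed.

Step 2
Reactants: 4 3-ethoxycyclohex-2-en-1-one; 3 2-methylhept-2-en-5-yn-4-one
Product: 6 rac-(E/Z)-3-ethoxy-6-(6-methyl-4-oxohepta-2,5-dien-2-yl)cyclohex-2-en-1-one, via lithium enolate 5 (not isolated)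
Conditions: LiN(iPr)2 (1.05 equiv, commercial solution), THF, −78 °C, 45 min; then 3 (1.0 equiv), −78 to −20 °C; AcOH (1.1 equiv), −78 °C
Reagents that add atoms: none
Why: Stork–Danheiser kinetic deprotonation of the vinylogous ester at C6 followed by Michael addition of the enolate to the alkyne β-carbon of the ynone (C6–C7 bond), the doubly activated C6–H of the adduct quenching the allenolate so that the resulting 1,5-dicarbonyl anion is a thermodynamic sink; C6 is formed racemic and C7=C8 as an E/Z mixture, and both are erased in the next step.

Step 3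
Reactants: 6 rac-(E/Z)-3-ethoxy-6-(6-methyl-4-oxohepta-2,5-dien-2-yl)cyclohex-2-en-1-one
Product: 7 (6S)-3-ethoxy-7,11,11-trimethylspiro[5.5]undeca-2,7-diene-1,9-dione
Conditions: O-allyl-N-(9-anthracenylmethyl)cinchonidinium bromide (10 mol%), Cs2CO3 (0.3 equiv), toluene, 0 °C to rt
Reagents that add atoms: none
Why: Proposed new method: deprotonation of the doubly activated C6–H gives a planar vinylogous diketonate whose C7=C8 geometry equilibrates and whose C6 terminus attacks C11 of the dimethylvinyl ketone (intramolecular Michael addition, equivalently an oxy-anion-accelerated disrotatory 6π-electrocyclisation of the C6=C7–C8=C9(O−)–C10=C11 triene), closing ring A onto ring B through the same C6–C11 bond and with the same polarity as the γ-bisabolene → chamigrene cyclisation and leaving the 7,8-alkene of the α-chamigrene series, while the cinchona ammonium cation ion-paired with the anion shields one face of C6 and so sets the spiro centre as 6S (the pseudo-enantiomeric cinchoninium salt is used if the sense proves opposite); the closest known reactions are cinchona phase-transfer-catalysed asymmetric 6π-electrocyclisations and intramolecular Michael additions, and base-mediated [5+1] double-Michael spiroannulations of cross-conjugated dienones.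

Step 4
Reactants: 7 (6S)-3-ethoxy-7,11,11-trimethylspiro[5.5]undeca-2,7-diene-1,9-dione
Product: 8 (6S,9S)-3-ethoxy-9-hydroxy-7,11,11-trimethylspiro[5.5]undeca-2,7-dien-1-one
Conditions: (R)-2-methyl-CBS-oxazaborolidine [(R)-1-methyl-3,3-diphenyltetrahydro-1H,3H-pyrrolo[1,2-c][1,3,2]oxazaborole] (20 mol%), catecholborane (1.5 equiv), toluene, −78 °C; aq. NaOH work-up
Reagents that add atoms: none
Why: Corey–Bakshi–Shibata reduction, in which the oxazaborolidine-bound borane delivers hydride to one face of the ring A enone carbonyl under catalyst control (the trisubstituted alkenyl arm taken as the large group; the (S)-catalyst is used if the sense proves opposite), setting C9 as S irrespective of the remote spiro centre while the electron-rich vinylogous ester carbonyl does not react at −78 °C, so that the minor enantiomer from step 3 becomes a separable diastereomer here.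

Step 5
Reactants: 8 (6S,9S)-3-ethoxy-9-hydroxy-7,11,11-trimethylspiro[5.5]undeca-2,7-dien-1-one
Product: 9 (6S,7R,8S,9S)-3-ethoxy-7,8-epoxy-9-hydroxy-7,11,11-trimethylspiro[5.5]undec-2-en-1-one
Conditions: VO(acac)2 (3 mol%), t-BuOOH (1.5 equiv), CH2Cl2, 0 °C to rt
Reagents that add atoms: tert-butyl hydroperoxide, CC(C)(C)OO
Why: Hydroxyl-directed (Sharpless–Michaelson) vanadium-catalysed epoxidation, in which the vanadate ester of the C9 allylic alcohol delivers the peroxide oxygen to the alkene face syn to the hydroxyl, setting C7 (and transiently C8) with the C7–O bond cis to the C9 hydroxyl, while the push–pull enol ether alkene of ring B is not attacked.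

Step 6
Reactants: 9 (6S,7R,8S,9S)-3-ethoxy-7,8-epoxy-9-hydroxy-7,11,11-trimethylspiro[5.5]undec-2-en-1-one
Product: 11 (6S,7S,9S)-7,9-dihydroxy-7,11,11-trimethylspiro[5.5]undec-1-en-3-one, via triol enol ether 10 (not isolated)
Conditions: LiAlH4 (3 equiv), THF, 0 °C to reflux; then 1 M HCl, THF, rt
Reagents that add atoms: water, O
Why: LiAlH4 opens the trisubstituted epoxide by SN2 attack at the less hindered secondary C8 (Fürst–Plattner opening that leaves the tertiary C7–O bond and its configuration untouched) and reduces the vinylogous ester carbonyl, and aqueous acid then hydrolyses the enol ether and eliminates the C1 hydroxyl (Stork–Danheiser transposition) to give the 4,4-disubstituted cyclohexenone with C1=C2 on the former carbonyl side, so no new stereocentre is created and the spiro configuration is carried over.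

Step 7
Reactants: 11 (6S,7S,9S)-7,9-dihydroxy-7,11,11-trimethylspiro[5.5]undec-1-en-3-one
Product: 12 (3E,6S,7S,9S)-3-(bromomethylidene)-7,11,11-trimethylspiro[5.5]undec-1-ene-7,9-diol
Conditions: [Ph3PCH2Br]Br (3.0 equiv), KOtBu (2.8 equiv), THF, −78 °C; then 11, −78 to 0 °C
Reagents that add atoms: (bromomethyl)triphenylphosphonium bromide, BrC[P+](c1ccccc1)(c1ccccc1)c1ccccc1.[Br-]
Why: Wittig bromomethylenation of the enone carbonyl with Ph3P=CHBr (1,2-addition; the hydroxyls stay protonated because no excess base is present, which also avoids a retro-vinylogous-aldol opening of ring A), the geometry not being reagent-controlled so that the E isomer, with bromine syn to the bulkier sp3 C4 arm as the kinetic Wittig model predicts, is separated from the Z isomer by chromatography.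

Step 8
Reactants: 12 (3E,6S,7S,9S)-3-(bromomethylidene)-7,11,11-trimethylspiro[5.5]undec-1-ene-7,9-diol
Product: 13 (3E,6S,7S,9R)-9-bromo-3-(bromomethylidene)-7,11,11-trimethylspiro[5.5]undec-1-en-7-ol
Conditions: CBr4 (1.5 equiv), PPh3 (1.6 equiv), CH2Cl2, 0 °C to rt
Reagents that add atoms: tetrabromomethane, BrC(Br)(Br)Br
Why: Appel reaction, in which the secondary C9 hydroxyl is converted into an alkoxyphosphonium ion and displaced by bromide in an SN2 step with inversion (axial leaving group to equatorial bromide, 9S to 9R), the tertiary C7 hydroxyl and the vinyl bromide remaining untouched.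

## Compound list

1 | 3-methylbut-2-enoyl chloride | CC(C)=CC(=O)Cl | starting material
2 | trimethyl(prop-1-yn-1-yl)silane | CC#C[Si](C)(C)C | starting material
3 | 2-methylhept-2-en-5-yn-4-one | CC#CC(=O)C=C(C)C | intermediate
4 | 3-ethoxycyclohex-2-en-1-one | CCOC1=CC(=O)CCC1 | starting material
5 | lithium 5-ethoxycyclohexa-1,5-dien-1-olate (kinetic C6 enolate of 4, not isolated) | [Li+].[O-]C1=CCCC(OCC)=C1 | intermediate
6 | rac-(E/Z)-3-ethoxy-6-(6-methyl-4-oxohepta-2,5-dien-2-yl)cyclohex-2-en-1-one | CCOC1=CC(=O)C(CC1)C(C)=CC(=O)C=C(C)C | intermediate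
7 | (6S)-3-ethoxy-7,11,11-trimethylspiro[5.5]undeca-2,7-diene-1,9-dione | CC1(C)CC(=O)C=C(C)[C@@]12C(=O)C=C(OCC)CC2 | intermediate
8 | (6S,9S)-3-ethoxy-9-hydroxy-7,11,11-trimethylspiro[5.5]undeca-2,7-dien-1-one | CC1(C)C[C@H](O)C=C(C)[C@@]12C(=O)C=C(OCC)CC2 | intermediate
9 | (6S,7R,8S,9S)-3-ethoxy-7,8-epoxy-9-hydroxy-7,11,11-trimethylspiro[5.5]undec-2-en-1-one | CC1(C)C[C@H](O)[C@@H]3O[C@]3(C)[C@@]12C(=O)C=C(OCC)CC2 | intermediate
10 | (6R,7S,9S)-3-ethoxy-7,11,11-trimethylspiro[5.5]undec-2-ene-1,7,9-triol (C1 epimers, not isolated) | CC1(C)C[C@H](O)C[C@](C)(O)[C@@]12C(O)C=C(OCC)CC2 | intermediate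
11 | (6S,7S,9S)-7,9-dihydroxy-7,11,11-trimethylspiro[5.5]undec-1-en-3-one | CC1(C)C[C@H](O)C[C@](C)(O)[C@@]12C=CC(=O)CC2 | intermediate
12 | (3E,6S,7S,9S)-3-(bromomethylidene)-7,11,11-trimethylspiro[5.5]undec-1-ene-7,9-diol | CC1(C)C[C@H](O)C[C@](C)(O)[C@@]12C=C/C(=C/Br)CC2 | intermediate
13 | (3E,6S,7S,9R)-9-bromo-3-(bromomethylidene)-7,11,11-trimethylspiro[5.5]undec-1-en-7-ol (CNP0234157.1) | CC1(C)C[C@@H](Br)C[C@](C)(O)[C@@]12C=C/C(=C/Br)CC2 | target

## Step count and risks

Total step count: 8. Longest linear sequence: 8 steps (1 and 2 → 3 → 6 → 7 → 8 → 9 → 11 → 12 → 13).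

The three steps most likely to fail:

First, the spirocyclisation (step 3). It has to join two fully substituted carbons, and the asymmetric induction by the chiral ammonium ion is without direct precedent, so the ring closure may be slow or poorly enantioselective. The fallback sets out from 6. The ring is closed without chiral control (DBU, toluene, 60 °C) to give the racemic spiro dienedione F1. F1 is then reduced with catecholborane and the same (R)-oxazaborolidine; because the catalyst fixes C9 as S in both enantiomers, the racemate becomes two diastereomeric allylic alcohols, 8 and its (6R,9S) isomer F2, which are separated by chromatography. The route is rejoined at 8. This is a resolution by reagent-controlled reduction in place of an asymmetric ring closure and gives at best half of the material.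

Second, the bromomethylenation (step 7). The Wittig reaction gives no reliable control of the C3=C15 geometry, and the E/Z mixture may be close to 1:1 and hard to separate. The fallback sets out from 11. A Wittig reaction with the dibromomethylene ylide from [Ph3PCHBr2]Br and KOtBu gives the gem-dibromodiene diol F3, which has no geometry to control. Hydrogenolysis with Bu3SnH and Pd(PPh3)4 (4 mol%) in toluene at rt then removes the bromine on the less hindered side, cis to the flat C1=C2 arm, and leaves the bromine syn to C4. The route is rejoined at 12.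

Third, the Appel reaction (step 8). The C9 carbinol is axial and flanked by a syn-axial hydroxyl and methyl, so elimination or dehydration of the tertiary alcohol may compete with substitution. The fallback sets out from 12. Both hydroxyls are tied into the six-membered cyclic sulfate F4 (1,1'-sulfonyldiimidazole, NaH, THF, −40 °C). LiBr in THF opens the sulfate at the secondary C9 with inversion to give the lithium 7-sulfate F5. Hydrolysis of the sulfate monoester (cat. H2SO4, wet THF) frees the tertiary alcohol, and the route is rejoined at 13, the target.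

Further compounds
F1 | step 3 | racemic 3-ethoxy-7,11,11-trimethylspiro[5.5]undeca-2,7-diene-1,9-dione | CC1(C)CC(=O)C=C(C)C12C(=O)C=C(OCC)CC2
F2 | step 3 | (6R,9S)-3-ethoxy-9-hydroxy-7,11,11-trimethylspiro[5.5]undeca-2,7-dien-1-one | CC1(C)C[C@H](O)C=C(C)[C@]12C(=O)C=C(OCC)CC2
F3 | step 7 | (6S,7S,9S)-3-(dibromomethylidene)-7,11,11-trimethylspiro[5.5]undec-1-ene-7,9-diol | CC1(C)C[C@H](O)C[C@](C)(O)[C@@]12C=CC(=C(Br)Br)CC2
F4 | step 8 | (3E,6S,7S,9S)-3-(bromomethylidene)-7,11,11-trimethylspiro[5.5]undec-1-ene-7,9-diyl cyclic sulfate | CC1(C)C[C@H]3C[C@](C)(OS(=O)(=O)O3)[C@@]12C=C/C(=C/Br)CC2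
F5 | step 8 | lithium (3E,6S,7S,9R)-9-bromo-3-(bromomethylidene)-7,11,11-trimethylspiro[5.5]undec-1-en-7-yl sulfate | CC1(C)C[C@@H](Br)C[C@](C)(OS(=O)(=O)[O-])[C@@]12C=C/C(=C/Br)CC2.[Li+]
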